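The whole plan depends on cutting the C1–C10 bond of the ten-membered carbocycle (ring A). The exocyclic methylene sits on C1 and the methoxycarbonyl group on the neighbouring C10. Each of these two sp2 ring atoms has just one carbon attached from outside, so a pair of vicinal ring ketones can stand for them, and these arise from two ester carbons. A sodium/Me3SiCl acyloin coupling joins the two carbons and closes ring A in one operation as a bis(silyl) enediol ether. Its precursor is an open-chain dimethyl diester. It already holds the C4/C5 methyl stereodiad, the cis C7=C8 alkene and a silyl-protected hydroxyethyl arm (C11–C12) on C5.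

Key step: step 11

Numbering: ring A = C1 (=CH2), C2, C3, C4 (CHMe), C5 (quaternary, Me), C6, C7=C8, C9=C10 (CO2Me); side chain C11 (CH2), C12 (carbinol); ring B = furan.
Assumption: the target SMILES requires (R)-2-methylbutanoate and this acid is bought as such; the facial sense in step 2 is taken from the accepted binding model of the catalyst, and the equally available mirror-image catalyst would be used should the sense prove opposite.

Step 1
Reactants: 1 but-3-en-2-one
Product: 2 2-(triisopropylsilyloxy)buta-1,3-diene
Conditions: i-Pr3SiOTf, Et3N, CH2Cl2, 0 °C to rt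
Reagents that add atoms: triisopropylsilyl triflate, CC(C)[Si](OS(=O)(=O)C(F)(F)F)(C(C)C)C(C)C
Why: Soft enolisation with O-silylation of the enone gives the 2-silyloxydiene, and the bulky silyl group is chosen because it should withstand the acidic cycloaddition catalyst better than trimethylsilyl.

Step 2
Reactants: 2 2-(triisopropylsilyloxy)buta-1,3-diene; 3 (E)-2-methylbut-2-enal
Product: 4 (1R,6R)-1,6-dimethyl-4-(triisopropylsilyloxy)cyclohex-3-ene-1-carbaldehyde
Conditions: (S)-3,3-diphenyl-1-(2-methylphenyl)tetrahydro-1H,3H-pyrrolo[1,2-c][1,3,2]oxazaborole (20 mol %), HN(SO2CF3)2 (18 mol %), CH2Cl2, −78 to −40 °C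
Reagents that add atoms: none
Why: Catalytic enantioselective Diels–Alder reaction in which the 2-silyloxy donor steers the para orientation, suprafacial addition to the E-enal places the two methyl groups cis, and the protonated oxazaborolidine (B–O coordination plus a formyl C–H···O contact, one face covered by phenyl and counter-ion) should send the diene to the Cα Re face, setting C5 and C4 together.

Step 3
Reactants: 4 (1R,6R)-1,6-dimethyl-4-(triisopropylsilyloxy)cyclohex-3-ene-1-carbaldehyde
Product: 5 [(4S,5R)-4-ethenyl-4,5-dimethylcyclohex-1-en-1-yl]oxy(triisopropyl)silane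
Conditions: MePPh3Br, KN(SiMe3)2, THF, 0 °C; then 4, 0 °C to rt
Reagents that add atoms: methyltriphenylphosphonium bromide, C[P+](c1ccccc1)(c1ccccc1)c1ccccc1.[Br-]
Why: Wittig methylenation of a non-enolisable aldehyde is reliable, leaves the silyl enol ether alone and cannot disturb the adjacent quaternary centre.

Step 4
Reactants: 5 [(4S,5R)-4-ethenyl-4,5-dimethylcyclohex-1-en-1-yl]oxy(triisopropyl)silane
Product: 7 2-[(1S,6R)-1,6-dimethyl-4-(triisopropylsilyloxy)cyclohex-3-en-1-yl]ethanol, via B-alkyl-9-BBN adduct 6 (not isolated)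
Conditions: 9-borabicyclo[3.3.1]nonane, THF, rt; then 30 % H2O2, aq NaOH, 0 °C
Reagents that add atoms: hydrogen peroxide, OO
Why: Hydroboration–oxidation with a bulky borane should pick the monosubstituted vinyl group over the trisubstituted silyl enol ether and place boron on the terminal carbon, giving the C11–C12 arm without any acid hydrolysis that would also destroy the regiodefined enol ether.

Step 5
Reactants: 7 2-[(1S,6R)-1,6-dimethyl-4-(triisopropylsilyloxy)cyclohex-3-en-1-yl]ethanol
Product: 9 (3R)-3-[(4R)-2-methoxy-4-methyloxan-4-yl]butanoic acid, via lactol acid 8 (not isolated)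
Conditions: O3, CH2Cl2, −78 °C; Me2S, −78 °C to rt; concentrate; MeOH, pyridinium p-toluenesulfonate (cat.), rt
Reagents that add atoms: ozone, [O-][O+]=O; methanol, CO
Why: Ozonolysis of the silyl enol ether delivers the C7 aldehyde and a carboxylic acid in different oxidation states, the free C12 hydroxyl captures the aldehyde as a six-membered lactol, and acetal exchange with methanol locks it, so aldehyde and alcohol are masked together for the homologation (the anomeric centre is a mixture and is lost in step 9).

Step 6
Reactants: 9 (3R)-3-[(4R)-2-methoxy-4-methyloxan-4-yl]butanoic acid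
Product: 11 (4R)-1-diazo-4-[(4R)-2-methoxy-4-methyloxan-4-yl]pentan-2-one, via mixed anhydride 10 (not isolated)
Conditions: i-BuOCOCl, N-methylmorpholine, THF, −20 °C; then CH2N2, Et2O, 0 °C
Reagents that add atoms: diazomethane, C=[N+]=[N-]
Why: First half of the Arndt–Eistert homologation, in which the mixed anhydride acylates diazomethane under near-neutral conditions that touch neither the acetal nor the stereodiad, no free aldehyde being present to consume the reagent.

Step 7
Reactants: 11 (4R)-1-diazo-4-[(4R)-2-methoxy-4-methyloxan-4-yl]pentan-2-one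
Product: 12 methyl (4R)-4-[(4R)-2-methoxy-4-methyloxan-4-yl]pentanoate
Conditions: AgO2CPh (10 mol %), Et3N, MeOH, rt, dark
Reagents that add atoms: methanol, CO
Why: Silver-catalysed Wolff rearrangement gives a ketene that methanol traps as the methyl ester; the migrating C3 methylene carries no stereocentre, and the chain gains the C3–C2–C1 length needed for a ten-membered ring.

Step 8
Reactants: 12 methyl (4R)-4-[(4R)-2-methoxy-4-methyloxan-4-yl]pentanoate
Product: 13 methyl (4R)-4-[(4R)-2-hydroxy-4-methyloxan-4-yl]pentanoate
Conditions: 1 M aq HCl, THF, rt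
Reagents that add atoms: water, O
Why: Mild acid hydrolysis of the cyclic acetal frees the lactol while the methyl ester survives at room temperature, and no silyl ether is present yet to be lost.

Step 9
Reactants: 13 methyl (4R)-4-[(4R)-2-hydroxy-4-methyloxan-4-yl]pentanoate; 14 (2-carboxyethyl)triphenylphosphonium bromide
Product: 17 dimethyl (3Z,6S,7R)-6-(2-hydroxyethyl)-6,7-dimethyldec-3-enedioate, via carboxylate ylide 15 (not isolated), via hydroxy acid 16 (not isolated)
Conditions: 14 (3 equiv), NaN(SiMe3)2 (6 equiv), THF, −78 to 0 °C; add 13, 0 °C to rt; 1 M HCl to pH 4; crude acid, CH2N2, Et2O, 0 °C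
Reagents that add atoms: diazomethane, C=[N+]=[N-]
Why: Wittig olefination of a lactol through its open hydroxy aldehyde with a non-stabilised ylide under lithium-free conditions should give the cis C7=C8 alkene by kinetic cis-oxaphosphetane formation; the carboxylate keeps the ylide from shedding phosphine, and base-free esterification leaves the β,γ double bond in place.

Step 10
Reactants: 17 dimethyl (3Z,6S,7R)-6-(2-hydroxyethyl)-6,7-dimethyldec-3-enedioate
Product: 18 dimethyl (3Z,6S,7R)-6-[2-(tert-butyldimethylsilyloxy)ethyl]-6,7-dimethyldec-3-enedioate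
Conditions: t-BuMe2SiCl, imidazole, CH2Cl2, rt
Reagents that add atoms: tert-butyldimethylsilyl chloride, CC(C)(C)[Si](C)(C)Cl
Why: Standard silylation of the primary alcohol gives an ether that is inert to sodium and to hot chlorosilane and removes the only acidic O–H before the reductive step.

Step 11
Reactants: 18 dimethyl (3Z,6S,7R)-6-[2-(tert-butyldimethylsilyloxy)ethyl]-6,7-dimethyldec-3-enedioate
Product: 19 (4R,5S,7Z)-5-[2-(tert-butyldimethylsilyloxy)ethyl]-4,5-dimethyl-1,10-bis(trimethylsilyloxy)cyclodeca-1(10),7-diene
Conditions: Na sand (8 equiv), Me3SiCl (10 equiv, freshly distilled), toluene, reflux, Ar; 18 added by syringe pump over 24 h (final about 0.005 M)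
Reagents that add atoms: chlorotrimethylsilane, C[Si](C)(C)Cl
Why: Each ester carbonyl accepts an electron from the metal, the two ketyl radical anions combine to make the C1–C10 bond, loss of two methoxides and uptake of two further electrons lead to the ring enediolate, and Me3SiCl caps both oxygens; this is the acyloin condensation in its chlorosilane-trapping (Rühlmann) form, the classical route to ten-membered carbocycles. Ring A closes end to end by this reductive carbonyl–carbonyl coupling of a chain held by both termini on the sodium surface, so no attack trajectory has to be met. No stereocentre is created, C4 and C5 lie away from every acidic position and pass through unchanged, and the new enediol double bond should be cis within the ring. Ring closure has to win over chain-to-chain coupling, which slow addition at high dilution provides and which the cis C7=C8 alkene and the quaternary C5 support by folding the chain. The doubly activated C9 hydrogens must stay in place, and excess Me3SiCl should secure this by converting methoxide into MeOSiMe3 at once, so that neither conjugation of the β,γ-unsaturated ester nor a Dieckmann closure can start. The isolated alkene and the alkyl silyl ether tolerate sodium in toluene, whereas an oxygenated furylic carbon probably would not, which is why ring B is attached only afterwards.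

Step 12
Reactants: 19 (4R,5S,7Z)-5-[2-(tert-butyldimethylsilyloxy)ethyl]-4,5-dimethyl-1,10-bis(trimethylsilyloxy)cyclodeca-1(10),7-diene
Product: 20 (4R,5S,7Z)-5-[2-(tert-butyldimethylsilyloxy)ethyl]-4,5-dimethylcyclodec-7-ene-1,10-dione
Conditions: Br2 (1.0 equiv, dilute solution), CH2Cl2, −78 °C; cold aq NaHCO3
Reagents that add atoms: none
Why: Bromine attacks the very electron-rich bis(silyloxy)alkene far faster than the isolated cis alkene and both O–Si bonds leave as Me3SiBr, the established direct oxidation of acyloin bis(silyl) ethers to 1,2-diketones.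

Step 13
Reactants: 20 (4R,5S,7Z)-5-[2-(tert-butyldimethylsilyloxy)ethyl]-4,5-dimethylcyclodec-7-ene-1,10-dione
Product: 22 (4R,5S,7Z,9E)-5-[2-(tert-butyldimethylsilyloxy)ethyl]-4,5-dimethyl-1-oxocyclodeca-7,9-dien-10-yl triflate, via potassium dienolate 21 (not isolated)
Conditions: KN(SiMe3)2 (1.05 equiv), THF, −78 °C; then N-(5-chloropyridin-2-yl)bis(trifluoromethanesulfonimide), −78 °C
Reagents that add atoms: N-(5-chloropyridin-2-yl)bis(trifluoromethanesulfonimide), O=S(=O)(N(c1ccc(Cl)cn1)S(=O)(=O)C(F)(F)F)C(F)(F)F
Why: Kinetic enolate formation and O-triflation, in which the C9 hydrogens (α to C10=O and allylic to C7=C8) are removed in preference to those at C2, so only C10 becomes the enol triflate; the new C9=C10 bond is expected cis within the ring because a trans double bond beside the cis C7=C8 would strain ring A.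

Step 14
Reactants: 22 (4R,5S,7Z,9E)-5-[2-(tert-butyldimethylsilyloxy)ethyl]-4,5-dimethyl-1-oxocyclodeca-7,9-dien-10-yl triflate
Product: 23 (4R,5S,7Z,9E)-5-[2-(tert-butyldimethylsilyloxy)ethyl]-4,5-dimethyl-1-methylidenecyclodeca-7,9-dien-10-yl triflate
Conditions: Cp2Ti(μ-CH2)(μ-Cl)AlMe2 (Tebbe reagent, 1.3 equiv), pyridine (cat.), THF–toluene, −40 to 0 °C; dilute aq NaOH quench
Reagents that add atoms: Tebbe reagent written as Cp2Ti=CH2·ClAlMe2, C=[Ti](C1C=CC=C1)C1C=CC=C1.C[Al](C)Cl
Why: Titanium-carbene (Tebbe) methylenation is non-basic and should convert the enolisable conjugated C1 ketone without deprotonation at C2 or C6; placing it before the carbonylation avoids ester methylenation and the 2-acyl dienoate stage that could close to a 2H-pyran.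

Step 15
Reactants: 23 (4R,5S,7Z,9E)-5-[2-(tert-butyldimethylsilyloxy)ethyl]-4,5-dimethyl-1-methylidenecyclodeca-7,9-dien-10-yl triflate
Product: 24 methyl (4R,5S,7Z,9E)-5-[2-(tert-butyldimethylsilyloxy)ethyl]-4,5-dimethyl-1-methylidenecyclodeca-7,9-diene-10-carboxylate
Conditions: Pd(PPh3)4 (5 mol %), CO (1 atm), MeOH, Et3N, DMF, rt to 40 °C
Reagents that add atoms: carbon monoxide, [C-]#[O+]; methanol, CO
Why: Palladium-catalysed methoxycarbonylation of an alkenyl triflate, in which zerovalent palladium inserts into the C10–O bond with retention of alkene geometry and CO insertion followed by methanolysis gives the dienoate at a temperature too low for sigmatropic hydrogen shifts.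

Step 16
Reactants: 24 methyl (4R,5S,7Z,9E)-5-[2-(tert-butyldimethylsilyloxy)ethyl]-4,5-dimethyl-1-methylidenecyclodeca-7,9-diene-10-carboxylate
Product: 25 methyl (4R,5S,7Z,9E)-5-(2-hydroxyethyl)-4,5-dimethyl-1-methylidenecyclodeca-7,9-diene-10-carboxylate
Conditions: HF·pyridine, pyridine, THF, 0 °C to rt
Reagents that add atoms: none
Why: Buffered fluoride desilylation frees the primary alcohol without the basic conditions that could shift the double bonds of the cross-conjugated triene ester.

Step 17
Reactants: 25 methyl (4R,5S,7Z,9E)-5-(2-hydroxyethyl)-4,5-dimethyl-1-methylidenecyclodeca-7,9-diene-10-carboxylate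
Product: 26 methyl (4R,5S,7Z,9E)-4,5-dimethyl-1-methylidene-5-(2-oxoethyl)cyclodeca-7,9-diene-10-carboxylate
Conditions: Dess–Martin periodinane, NaHCO3, CH2Cl2, 0 °C to rt
Reagents that add atoms: none
Why: Dess–Martin oxidation works under neutral buffered conditions, stops at the aldehyde and leaves the triene ester alone, the aldehyde having no α-stereocentre to lose.

Step 18
Reactants: 26 methyl (4R,5S,7Z,9E)-4,5-dimethyl-1-methylidene-5-(2-oxoethyl)cyclodeca-7,9-diene-10-carboxylate; 27 3-bromofuran
Product: 29 methyl (4R,5S,7Z,9E)-5-[2-(furan-3-yl)-2-hydroxyethyl]-4,5-dimethyl-1-methylidenecyclodeca-7,9-diene-10-carboxylate (both C12 epimers), via 3-furyllithium 28 (not isolated)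
Conditions: 27 (1.15 equiv), n-BuLi (1.1 equiv), Et2O, −78 °C; then 26 in THF, −78 °C; AcOH quench at −78 °C
Reagents that add atoms: none
Why: Bromine–lithium exchange and 1,2-addition, since at −78 °C 3-furyllithium keeps its position and adds to the aldehyde much faster than to the hindered conjugated ester; no control at C12 is sought because steps 19 and 20 reset this centre.

Step 19
Reactants: 29 methyl (4R,5S,7Z,9E)-5-[2-(furan-3-yl)-2-hydroxyethyl]-4,5-dimethyl-1-methylidenecyclodeca-7,9-diene-10-carboxylate
Product: 30 methyl (4R,5S,7Z,9E)-5-[2-(furan-3-yl)-2-oxoethyl]-4,5-dimethyl-1-methylidenecyclodeca-7,9-diene-10-carboxylate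
Conditions: Dess–Martin periodinane, NaHCO3, CH2Cl2, 0 °C
Reagents that add atoms: none
Why: Dess–Martin oxidation of the furylic alcohol merges both epimers into one ketone under conditions that a furan tolerates.

Step 20
Reactants: 30 methyl (4R,5S,7Z,9E)-5-[2-(furan-3-yl)-2-oxoethyl]-4,5-dimethyl-1-methylidenecyclodeca-7,9-diene-10-carboxylate
Product: 31 methyl (4R,5S,7Z,9E)-5-[(2R)-2-(furan-3-yl)-2-hydroxyethyl]-4,5-dimethyl-1-methylidenecyclodeca-7,9-diene-10-carboxylate
Conditions: (S)-1-methyl-3,3-diphenyltetrahydro-1H,3H-pyrrolo[1,2-c][1,3,2]oxazaborole (0.3 equiv), catecholborane (2 equiv), toluene, −78 °C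
Reagents that add atoms: none
Why: Corey–Bakshi–Shibata reduction, in which the ketone binds with the flat furyl group as the large and the unbranched C11 methylene as the small substituent, so the (S)-catalyst should deliver hydride to the Si face and set C12 as R by reagent control, while catecholborane at low temperature does not hydroborate the alkenes.

Step 21
Reactants: 31 methyl (4R,5S,7Z,9E)-5-[(2R)-2-(furan-3-yl)-2-hydroxyethyl]-4,5-dimethyl-1-methylidenecyclodeca-7,9-diene-10-carboxylate; 32 (R)-2-methylbutanoic acid
Product: 33 CNP0305973.1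
Conditions: 32, N,N'-dicyclohexylcarbodiimide, 4-(dimethylamino)pyridine (0.1 equiv), CH2Cl2, 0 °C to rt
Reagents that add atoms: none
Why: Steglich esterification acylates oxygen and so retains C12, and the low temperature with only catalytic nucleophilic base should keep the α-stereocentre of the purchased R acid intact.

Compound list
1 | but-3-en-2-one | C=CC(C)=O | starting material
2 | 2-(triisopropylsilyloxy)buta-1,3-diene | C=CC(=C)O[Si](C(C)C)(C(C)C)C(C)C | intermediate
3 | (E)-2-methylbut-2-enal | C/C=C(\C)C=O | starting material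
4 | (1R,6R)-1,6-dimethyl-4-(triisopropylsilyloxy)cyclohex-3-ene-1-carbaldehyde (methyls cis) | CC(C)[Si](OC1=CC[C@@](C)(C=O)[C@H](C)C1)(C(C)C)C(C)C | intermediate
5 | [(4S,5R)-4-ethenyl-4,5-dimethylcyclohex-1-en-1-yl]oxy(triisopropyl)silane | CC(C)[Si](OC1=CC[C@@](C)(C=C)[C@H](C)C1)(C(C)C)C(C)C | intermediate
6 | B-alkyl-9-borabicyclo[3.3.1]nonane adduct of 5 (boron on C12) | CC(C)[Si](OC1=CC[C@@](C)(CCB2C3CCCC2CCC3)[C@H](C)C1)(C(C)C)C(C)C | intermediate
7 | 2-[(1S,6R)-1,6-dimethyl-4-(triisopropylsilyloxy)cyclohex-3-en-1-yl]ethanol | CC(C)[Si](OC1=CC[C@@](C)(CCO)[C@H](C)C1)(C(C)C)C(C)C | intermediate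
8 | (3R)-3-[(4R)-2-hydroxy-4-methyloxan-4-yl]butanoic acid (anomers) | OC(=O)C[C@@H](C)[C@]1(C)CCOC(O)C1 | intermediate
9 | (3R)-3-[(4R)-2-methoxy-4-methyloxan-4-yl]butanoic acid (anomers) | OC(=O)C[C@@H](C)[C@]1(C)CCOC(OC)C1 | intermediate
10 | isobutyl carbonic mixed anhydride of 9 | CC(C)COC(=O)OC(=O)C[C@@H](C)[C@]1(C)CCOC(OC)C1 | intermediate
11 | (4R)-1-diazo-4-[(4R)-2-methoxy-4-methyloxan-4-yl]pentan-2-one | [N-]=[N+]=CC(=O)C[C@@H](C)[C@]1(C)CCOC(OC)C1 | intermediate
12 | methyl (4R)-4-[(4R)-2-methoxy-4-methyloxan-4-yl]pentanoate | COC(=O)CC[C@@H](C)[C@]1(C)CCOC(OC)C1 | intermediate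
13 | methyl (4R)-4-[(4R)-2-hydroxy-4-methyloxan-4-yl]pentanoate | COC(=O)CC[C@@H](C)[C@]1(C)CCOC(O)C1 | intermediate
14 | (2-carboxyethyl)triphenylphosphonium bromide | OC(=O)CC[P+](c1ccccc1)(c1ccccc1)c1ccccc1.[Br-] | starting material
15 | sodium 3-(triphenylphosphoranylidene)propanoate | [Na+].[O-]C(=O)CC=P(c1ccccc1)(c1ccccc1)c1ccccc1 | intermediate
16 | (3Z,6S,7R)-6-(2-hydroxyethyl)-10-methoxy-6,7-dimethyl-10-oxodec-3-enoic acid | COC(=O)CC[C@@H](C)[C@](C)(CCO)C/C=C\CC(=O)O | intermediate
17 | dimethyl (3Z,6S,7R)-6-(2-hydroxyethyl)-6,7-dimethyldec-3-enedioate | COC(=O)CC[C@@H](C)[C@](C)(CCO)C/C=C\CC(=O)OC | intermediate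
18 | dimethyl (3Z,6S,7R)-6-[2-(tert-butyldimethylsilyloxy)ethyl]-6,7-dimethyldec-3-enedioate | COC(=O)CC[C@@H](C)[C@](C)(CCO[Si](C)(C)C(C)(C)C)C/C=C\CC(=O)OC | intermediate
19 | ring A bis(trimethylsilyl) enediol ether, (4R,5S,7Z), enediol C1=C10 cis in the ring | C[Si](C)(C)O/C1=C(\O[Si](C)(C)C)CC[C@@H](C)[C@](C)(CCO[Si](C)(C)C(C)(C)C)C/C=C\C1 | intermediate
20 | ring A 1,10-dione, (4R,5S,7Z) | O=C1C(=O)CC[C@@H](C)[C@](C)(CCO[Si](C)(C)C(C)(C)C)C/C=C\C1 | intermediate
21 | potassium C10 dienolate of 20 | O=C1CC[C@@H](C)[C@](C)(CCO[Si](C)(C)C(C)(C)C)C/C=C\C=C/1[O-].[K+] | intermediate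
22 | C10 dienyl triflate, C1 ketone, (4R,5S,7Z,9E), both ring alkenes cis in the ring | O=C1CC[C@@H](C)[C@](C)(CCO[Si](C)(C)C(C)(C)C)C/C=C\C=C/1OS(=O)(=O)C(F)(F)F | intermediate
23 | C10 dienyl triflate, C1 exocyclic methylene | C=C1CC[C@@H](C)[C@](C)(CCO[Si](C)(C)C(C)(C)C)C/C=C\C=C/1OS(=O)(=O)C(F)(F)F | intermediate
24 | ring A triene methyl ester, C12 silyl ether | C=C1CC[C@@H](C)[C@](C)(CCO[Si](C)(C)C(C)(C)C)C/C=C\C=C/1C(=O)OC | intermediate
25 | ring A triene methyl ester, C12 primary alcohol | C=C1CC[C@@H](C)[C@](C)(CCO)C/C=C\C=C/1C(=O)OC | intermediate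
26 | ring A triene methyl ester, C12 aldehyde | C=C1CC[C@@H](C)[C@](C)(CC=O)C/C=C\C=C/1C(=O)OC | intermediate
27 | 3-bromofuran | Brc1ccoc1 | starting material
28 | 3-furyllithium | [Li]c1ccoc1 | intermediate
29 | furyl carbinol, C12 epimers | C=C1CC[C@@H](C)[C@](C)(CC(O)c2ccoc2)C/C=C\C=C/1C(=O)OC | intermediate
30 | 3-furyl ketone at C12 | C=C1CC[C@@H](C)[C@](C)(CC(=O)c2ccoc2)C/C=C\C=C/1C(=O)OC | intermediate
31 | (12R)-furyl carbinol | C=C1CC[C@@H](C)[C@](C)(C[C@@H](O)c2ccoc2)C/C=C\C=C/1C(=O)OC | intermediate
32 | (R)-2-methylbutanoic acid | CC[C@@H](C)C(=O)O | starting material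
33 | CNP0305973.1, (4R,5S,7Z,9E,12R), (R)-2-methylbutanoate | C=C1CC[C@@H](C)[C@](C)(C[C@@H](OC(=O)[C@H](C)CC)c2ccoc2)C/C=C\C=C/1C(=O)OC | target

Total step count: 21. Longest linear sequence: 21 steps (1 to 33).

Steps most likely to fail

Step 11. Chain-to-chain coupling and oligomerisation may outrun ring closure. Metalation at the doubly activated C9 may also lead to O-silylation or to migration of the double bond into conjugation, followed by over-reduction. The fallback sets out from diester 18. Reduction with i-Bu2AlH (2 equiv, toluene, −78 °C) would give the (Z)-dialdehyde F1, used at once. Slow addition to TiCl3(DME)1.5 and Zn–Cu in DME at room temperature would form the same C1–C10 bond by intramolecular pinacol coupling, giving the ring 1,2-diol F2. A double Swern oxidation would then return to the route at dione 20.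

Step 13. Enolisation may give the C9=C10 bond trans within the ring or erode the cis geometry at C7=C8. The strong base may also start a transannular aldol or a benzilic-type contraction of the dione. The fallback sets out from dione 20. Soft enolisation with Et3SiOTf and Et3N in CH2Cl2 under equilibrating conditions would give the neutral triethylsilyl dienol ether F3, which can be purified and sorted by geometry. CsF with PhN(SO2CF3)2 in DME would then exchange silicon for triflyl on the stereodefined enolate, coming back at triflate 22.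

Step 14. The carbene may attack the transannularly shielded ketone too slowly, the aluminium Lewis acid may cost the triflate, or the alkenes may be drawn into side reactions. The fallback sets out from triflate 22. Addition of Me3SiCH2Li with CeCl3 (THF, −78 °C) would give the β-hydroxysilane F4. Peterson elimination with BF3·OEt2 in CH2Cl2 at low temperature would come back at methylene triflate 23.

Further compounds
F1 | step 11 | (3Z,6S,7R)-6-[2-(tert-butyldimethylsilyloxy)ethyl]-6,7-dimethyldec-3-enedial | O=CCC[C@@H](C)[C@](C)(CCO[Si](C)(C)C(C)(C)C)C/C=C\CC=O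
F2 | step 11 | ring A 1,10-diol, (4R,5S,7Z), carbinol centres unassigned | OC1C(O)CC[C@@H](C)[C@](C)(CCO[Si](C)(C)C(C)(C)C)C/C=C\C1
F3 | step 13 | C10 triethylsilyl dienol ether of 20, (7Z,9E) | O=C1CC[C@@H](C)[C@](C)(CCO[Si](C)(C)C(C)(C)C)C/C=C\C=C/1O[Si](CC)(CC)CC
F4 | step 14 | C1 tertiary alcohol bearing CH2SiMe3, C10 triflate, C1 unassigned | C[Si](C)(C)CC1(O)CC[C@@H](C)[C@](C)(CCO[Si](C)(C)C(C)(C)C)C/C=C\C=C/1OS(=O)(=O)C(F)(F)F
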